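2.67 min is the time to fill with target as read off the oak run, and the cedar run reads 7.14 min, which is longer.

| flask | starting material | protic impurity | temperature | remark | time |
|---|---|---|---|---|---|
| cedar | 0.054 M | 0.023 M | 0 °C | run made earlier |  |
| oak | 0.054 M | 0.036 M | 12 °C | run made earlier |  |
| Tuesday's | 0.054 M | 0.0162 M | 20 °C |  | 15 min |
| Friday's | 0.054 M | 0.0162 M | 5 °C |  | 15 min |

- cedar (time / min: target / %): 2.00: 7; 4.00: 10; 5.00: 12; 8.00: 15; 15.0: 22; 25.0: 25
- oak (time / min: target / %): 0.667: 8; 2.00: 19; 3.00: 22; 5.00: 27; 6.00: 29; 10.0: 32

(scatter of a reading: 1.5 percentage points)

1. which flask leads in amount of target, in percent of the starting material charged ("all alike" within 1.5 percentage points) (Tuesday's / Friday's / all alike)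
2. how much target is there at the end, in percent of the starting material charged: Tuesday's
3. how much target is there at the end, in percent of the starting material charged: Friday's

- the earlier runs were read with a standard deviation of 1.5 percentage points

Take the last reading of target and divide it by the opening slope. Assume that the starting material decays first-order and that this quotient is the time constant. Let its logarithm run straight with temperature through the two runs, though they differ in protic impurity too. My reckoning for Tuesday's flask gives 1.38 min, the filling time. Integrate the first-order loss: [starting material] falls as the exponential of minus time over filling time.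

Now run Tuesday's flask slowly. Stretch the last readings the same way, and the plateau comes to 37.7 %. In the first instants of Tuesday's flask, expect an opening slope of 0.273 min⁻¹, as a fraction of the charge. After one filling time, the exponential leaves 36.8 % of the starting material. At 15 min, the exponential leaves 0.00196 %, so expect Tuesday's flask to sit on its plateau.

Friday's flask has a filling time of 4.74 min, longer than Tuesday's. It should leave 4.22 % of its starting material and hold 26.5 % of target. Both flasks carry less protic impurity than either run, so expect somewhat more target than these figures.

The forecast names Tuesday's as leader, as I do, but its numbers stand higher: 64 % for Tuesday's and 36 % for Friday's. It warns: “The mechanism is uncertain and temperature and impurity are confounded”.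

The flask gives 46.9 % for Tuesday's and 30.7 % for Friday's, so Tuesday's leads. Tuesday's lies below the forecast and above my reckoning.

    starting material + protic impurity → quenched substrate (k = 0.110 L mol⁻¹ s⁻¹, Ea = 53.0 kJ mol⁻¹)
    starting material → decomposition product (k = 9.80 × 10⁻⁷ s⁻¹, Ea = 92.0 kJ mol⁻¹)
    starting material → target, rate k3*[starting material]/(1 + ([starting material]/sat3)) (40.0 mM, k = 0.00250 s⁻¹, Ea = 74.0 kJ mol⁻¹)
    2 starting material → homo dimer (k = 0.0550 L mol⁻¹ s⁻¹, Ea = 36.0 kJ mol⁻¹)
    (constants at 5 °C)

Tuesday's flask ran 10.9 filling times and holds 0.0953 % of starting material at 7.50 min, so a tenfold time changes nothing. Friday's flask ran 3.16 filling times and still holds 2.58 % of starting material at 15.0 min, and its target reaches 32.7 % at 150 min. The loss of starting material to homo dimer is the main reason Tuesday's target stops where it does: homo dimer holds 33.4 % of the charge, and Tuesday's flask without that step gives 74.9 % of target.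

The runs are simulated for an exercise.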